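If a rate falls as the reciprocal of time, each power of ten in time adds the same amount of product, so I reckoned in decades of time.

| flask | solid substrate | coupling partner | remark | time |
|---|---|---|---|---|
| ochre | 0.10 M | 1 equiv | the very flask that is asked about, followed so far |  |
| grey | 0.15 M | 1 equiv | run made earlier |  |
| flask | 0.10 M | 1.00 equiv |  | 2.0 d |

| run | time / h | target / % | dissolved substrate / % |
|---|---|---|---|
| ochre | 1.00 | 2.0 | 39.9 |
| ochre | 3.00 | 5.2 | 46.7 |
| ochre | 5.00 | 8.5 | 47.3 |
| ochre | 8.00 | 12.0 | 47.5 |
| ochre | 12.0 | 15.1 | 47.8 |
| ochre | 15.0 | 17.6 | 47.9 |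
| ochre | 20.0 | 21.0 | 48.4 |
| grey | 4.00 | 6.2 | 32.0 |
| grey | 6.00 | 10.2 | 31.6 |
| grey | 8.00 | 10.9 | 31.8 |
| grey | 15.0 | 15.2 | 32.1 |
| grey | 20.0 | 16.4 | 31.4 |
| grey | 30.0 | 18.6 | 32.1 |
| grey | 50.0 | 20.7 | 31.8 |

(standard deviation of a reading: 0.5 percentage points)
- as a solid, counted per litre of solution: solid substrate
- at the start none of the solid substrate is in solution
- dissolved substrate means what is dissolved; the solid is not counted in it
- amount of target at 2.0 d, in percent of the solid substrate charged
- concentration of dissolved substrate in solution at 2.0 d, in percent of saturation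

In the ochre run the target grew at 0.00163 M h⁻¹ early and at 7.37 × 10⁻⁴ M h⁻¹ late, a slowing by a factor of 2.20. Dissolved substrate barely moved, near 48.4%, so I took the coupling as pseudo-first-order in the partner. Coupling had used 21.0% of the partner, which gives a factor of 1.27, less than the slowing. So I supposed a further partner loss, second order as in step growth, which forgets its charge. The runs allowed that: between 8.00 h and 20.0 h ochre gained 0.00900 M and grey, with its larger charge, 0.00825 M.

The last grey readings gave 0.0162 M for the decade gain, the target added per litre while time grows by a power of ten. Ochre had 0.380 of a decade to go, so I reckoned 27.2%, with solid still present. The forecast said 30% (27% to 33%), above mine, and 100% of saturation, picturing “a catalyst dying per turnover”.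

The flask gave 24.9% and 99.8%.

    solid substrate ⇌ dissolved substrate, rate k1*(cs1 - [dissolved substrate]) while solid is left; crystals form when [dissolved substrate] > cs1 (solubility = 48.0 mM, k = 1.90 h⁻¹)
    dissolved substrate + coupling partner → target (k = 0.600 L mol⁻¹ h⁻¹)
    2 coupling partner → self-condensation product A (k = 0.740 L mol⁻¹ h⁻¹)
    2 solid substrate → self-condensation product B (k = 5.40 × 10⁻⁴ L mol⁻¹ h⁻¹)
    target ⇌ isomer of the product (K = 1.40, k = 0.00520 h⁻¹)

At 2.00 d this flask made target 1.33 times faster than it used it up, so its late gain was a difference of two rates. Between 1.00 d and 2.00 d it added 3.3 percentage points, or 0.0111 M per decade, below the carried 0.0162 M. For the same recipe read at 12 h, the decade gain run back from the ochre reading at 20.0 h gives 17.4%; the computed result is 15.8%.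

Readings and results were computed on assumed constants, and the scatter is random.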